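**Plan**
1. Retrosynthesis: four benzyl ethers are removed last; ring C is opened at O1–C2 to an open α-(flavanon-8''-yl)-2',4-dihydroxychalcone; the C3–C8'' bond is cut (Suzuki–Miyaura) into an (S)-flavanone 8-boronate (rings D/F/E) and an α-iodochalcone (rings A and B); the flavanone is cut at C2''–aryl (conjugate addition to a chromone) and the iodochalcone at the carbonyl–alkyne bond (aldehyde plus acetylide).
2. Forward: ring F is built as a chromone on ring D, ring E is added, C8'' is iodinated and borylated; rings A and B are joined through an ynone that is hydrostannylated and iodinated; cross-coupling unites the halves, desilylation frees two phenols, ring C closes last, and hydrogenolysis gives the target.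
3. Enabling feature: C2 of flavanone 1 is benzylic to ring B, whose 4'-hydroxyl is free and para to it, so the open chalcone can tautomerise to a para-quinone methide that is electrophilic at C2 and is trapped by the ring A 2'-hydroxyl (O1–C2).
4. Stereochemistry: C2'' (S) comes from a ligand-controlled conjugate addition, C2 (R) from the chiral phosphoric acid, and C3 (S) from equilibration to the 2,3-trans arrangement.

Key step: step 15

Assumption (step 3): the (R)-antipode of t-BuPyOx is taken to give the (2S)-flavanone, by analogy with the sense of aryl transfer to cyclic enones; if the sense is opposite, the (S)-ligand is used.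
Assumption (step 15): (R)-TRIP is written as the acid antipode that gives (2R); no precedent fixes the sense, so the antipode is chosen by experiment.
Remark: the alkene of 19–21 is drawn as formed by syn-hydrostannation (ring B cis to the aroyl group); its geometry is lost in quinone methide 22 and does not matter. Benzyl ethers replace acid-labile acetals as the permanent groups because the chromone synthesis of step 2 uses strong acid.

Step 1
Reactants: 1 2',4',6'-trihydroxyacetophenone
Product: 2 1-[2,4-bis(benzyloxy)-6-hydroxyphenyl]ethan-1-one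
Conditions: BnBr (2.05 equiv), K2CO3, DMF, 0 °C to rt
Reagents that add atoms: benzyl bromide BrCc1ccccc1
Why: Williamson ether synthesis in which the two non-chelated hydroxyls are alkylated while the hydroxyl hydrogen-bonded to the acetyl group stays free, the usual outcome for phloroacetophenone with two equivalents of benzyl bromide.

Step 2
Reactants: 2 1-[2,4-bis(benzyloxy)-6-hydroxyphenyl]ethan-1-one
Product: 4 5,7-bis(benzyloxy)-4H-chromen-4-one, via enaminone 3 (not isolated)
Conditions: Me2NCH(OMe)2, toluene, 100 °C; then conc. HCl, CH2Cl2, rt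
Reagents that add atoms: N,N-dimethylformamide dimethyl acetal COC(OC)N(C)C
Why: Enaminone formation followed by acid-induced cyclisation with loss of dimethylamine is the standard chromone synthesis from 2'-hydroxyacetophenones, and benzyl ethers tolerate the acid.

Step 3
Reactants: 4 5,7-bis(benzyloxy)-4H-chromen-4-one; 5 4-methoxyphenylboronic acid
Product: 6 (2S)-5,7-bis(benzyloxy)-2-(4-methoxyphenyl)chroman-4-one
Conditions: Pd(OCOCF3)2 (5 mol%), (R)-t-BuPyOx (6 mol%), NH4PF6 (30 mol%), H2O (5 equiv), ClCH2CH2Cl, 60 °C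
Reagents that add atoms: none
Why: Asymmetric conjugate addition of an arylboronic acid to a chromone catalysed by divalent palladium (aryl transfer to C2, then protonation of the palladium enolate by water), in which the pyridine-oxazoline ligand selects the face of C2 and so sets C2'' as (S).

Step 4
Reactants: 6 (2S)-5,7-bis(benzyloxy)-2-(4-methoxyphenyl)chroman-4-one
Product: 7 (2S)-5,7-bis(benzyloxy)-8-iodo-2-(4-methoxyphenyl)chroman-4-one
Conditions: NIS (1.05 equiv), CF3CO2H (cat.), MeCN, 0 °C
Reagents that add atoms: N-iodosuccinimide O=C1CCC(=O)N1I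
Why: Electrophilic aromatic iodination of the phloroglucinol-type ring D, expected at C8 (between the 7-benzyloxy group and the ring oxygen) rather than at C6 (flanked by two benzyloxy groups), as is usual for 5-O-alkylated 5,7-dioxygenated flavonoids; C2'' is not involved.

Step 5
Reactants: 7 (2S)-5,7-bis(benzyloxy)-8-iodo-2-(4-methoxyphenyl)chroman-4-one
Product: 8 (2S)-5,7-bis(benzyloxy)-2-(4-methoxyphenyl)-8-(4,4,5,5-tetramethyl-1,3,2-dioxaborolan-2-yl)chroman-4-one
Conditions: B2pin2, PdCl2(dppf) (5 mol%), KOAc, 1,4-dioxane, 85 °C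
Reagents that add atoms: bis(pinacolato)diboron CC1(C)OB(OC1(C)C)B1OC(C)(C)C(C)(C)O1
Why: Miyaura borylation of an aryl iodide, in which acetate is too weak a base to enolise the chromanone, so ring F should stay closed and C2'' should keep its configuration.

Step 6
Reactants: 9 2,4,6-trihydroxybenzaldehyde
Product: 10 2,4-bis(benzyloxy)-6-hydroxybenzaldehyde
Conditions: BnBr (2.05 equiv), K2CO3, DMF, 0 °C to rt
Reagents that add atoms: benzyl bromide BrCc1ccccc1
Why: Williamson ether synthesis that again leaves the hydroxyl chelated to the formyl group free.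

Step 7
Reactants: 10 2,4-bis(benzyloxy)-6-hydroxybenzaldehyde
Product: 11 2,4-bis(benzyloxy)-6-[(triisopropylsilyl)oxy]benzaldehyde
Conditions: TIPSOTf, 2,6-lutidine, CH2Cl2, 0 °C
Reagents that add atoms: triisopropylsilyl trifluoromethanesulfonate CC(C)[Si](OS(=O)(=O)C(F)(F)F)(C(C)C)C(C)C
Why: Silylation of a hydrogen-bonded phenol with a silyl triflate and a hindered pyridine base; the aldehyde cannot enolise, and the bulky silyl group is chosen to survive the organolithium step and the later aqueous base.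

Step 8
Reactants: 12 4-hydroxybenzaldehyde
Product: 13 4-[(triisopropylsilyl)oxy]benzaldehyde
Conditions: TIPSCl, imidazole, DMF, rt
Reagents that add atoms: chlorotriisopropylsilane CC(C)[Si](Cl)(C(C)C)C(C)C
Why: Standard silyl ether formation of a phenol with silyl chloride and imidazole.

Step 9
Reactants: 13 4-[(triisopropylsilyl)oxy]benzaldehyde
Product: 14 [4-(2,2-dibromovinyl)phenoxy]triisopropylsilane
Conditions: CBr4, PPh3, CH2Cl2, 0 °C
Reagents that add atoms: carbon tetrabromide BrC(Br)(Br)Br
Why: First stage of the Corey–Fuchs reaction, a Wittig-type dibromo-olefination of an aromatic aldehyde.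

Step 10
Reactants: 14 [4-(2,2-dibromovinyl)phenoxy]triisopropylsilane; 11 2,4-bis(benzyloxy)-6-[(triisopropylsilyl)oxy]benzaldehyde
Product: 16 1-[2,4-bis(benzyloxy)-6-(triisopropylsilyloxy)phenyl]-3-[4-(triisopropylsilyloxy)phenyl]prop-2-yn-1-ol (racemic), via lithium acetylide 15 (not isolated)
Conditions: 14, n-BuLi (2.1 equiv), THF, −78 to 0 °C; then 11, −78 °C; AcOH, −78 °C
Reagents that add atoms: none
Why: Second stage of the Corey–Fuchs sequence (Br/Li exchange, carbenoid rearrangement, deprotonation) gives the lithium acetylide, which adds 1,2 to the aldehyde; the cold acidic quench is meant to prevent migration of the ortho silyl group to the new alkoxide, and the racemic carbinol centre disappears in step 11.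

Step 11
Reactants: 16 1-[2,4-bis(benzyloxy)-6-(triisopropylsilyloxy)phenyl]-3-[4-(triisopropylsilyloxy)phenyl]prop-2-yn-1-ol
Product: 17 1-[2,4-bis(benzyloxy)-6-(triisopropylsilyloxy)phenyl]-3-[4-(triisopropylsilyloxy)phenyl]prop-2-yn-1-one
Conditions: Dess–Martin periodinane, CH2Cl2, rt
Reagents that add atoms: none
Why: Dess–Martin oxidation of a benzylic propargylic alcohol to the ynone under near-neutral conditions that leave silyl and benzyl ethers alone.

Step 12
Reactants: 17 1-[2,4-bis(benzyloxy)-6-(triisopropylsilyloxy)phenyl]-3-[4-(triisopropylsilyloxy)phenyl]prop-2-yn-1-one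
Product: 19 (E)-1-[2,4-bis(benzyloxy)-6-(triisopropylsilyloxy)phenyl]-2-iodo-3-[4-(triisopropylsilyloxy)phenyl]prop-2-en-1-one, via alpha-stannyl enone 18 (not isolated)
Conditions: Bu3SnH, Pd(PPh3)4 (3 mol%), THF, 0 °C to rt; then I2, CH2Cl2, 0 °C
Reagents that add atoms: iodine II
Why: Palladium-catalysed hydrostannation of an ynone is a syn addition that places tin alpha to the carbonyl, and iododestannylation then replaces tin by iodine with retention, faster than iodine can attack the electron-rich rings.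

Step 13
Reactants: 19 (E)-1-[2,4-bis(benzyloxy)-6-(triisopropylsilyloxy)phenyl]-2-iodo-3-[4-(triisopropylsilyloxy)phenyl]prop-2-en-1-one; 8 (2S)-5,7-bis(benzyloxy)-2-(4-methoxyphenyl)-8-(4,4,5,5-tetramethyl-1,3,2-dioxaborolan-2-yl)chroman-4-one
Product: 20 (2S)-5,7-bis(benzyloxy)-8-{(Z)-3-[2,4-bis(benzyloxy)-6-(triisopropylsilyloxy)phenyl]-3-oxo-1-[4-(triisopropylsilyloxy)phenyl]prop-1-en-2-yl}-2-(4-methoxyphenyl)chroman-4-one
Conditions: Pd(OAc)2 (5 mol%), SPhos (10 mol%), K3PO4, toluene/H2O (10:1), 40 °C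
Reagents that add atoms: none
Why: Suzuki–Miyaura coupling of an alpha-iodo enone with an arylboronate, as in the arylation of 3-iodochromones (cyclic alpha-iodo enones), with SPhos chosen for the di-ortho-substituted boron partner and mild phosphate at 40 °C chosen to spare the silyl ethers and the base-labile C2'' centre.

Step 14
Reactants: 20 (2S)-5,7-bis(benzyloxy)-8-{(Z)-3-[2,4-bis(benzyloxy)-6-(triisopropylsilyloxy)phenyl]-3-oxo-1-[4-(triisopropylsilyloxy)phenyl]prop-1-en-2-yl}-2-(4-methoxyphenyl)chroman-4-one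
Product: 21 (2S)-5,7-bis(benzyloxy)-8-{(Z)-3-[2,4-bis(benzyloxy)-6-hydroxyphenyl]-1-(4-hydroxyphenyl)-3-oxoprop-1-en-2-yl}-2-(4-methoxyphenyl)chroman-4-one
Conditions: Bu4NF/AcOH (1:1, 2.5 equiv), THF, 0 °C; pH 5 buffer work-up
Reagents that add atoms: none
Why: Fluoride cleavage of aryl silyl ethers, buffered with acetic acid so that no free phenoxide should start an uncatalysed oxa-Michael closure or open ring F; the diphenol is used promptly.

Step 15
Reactants: 21 (2S)-5,7-bis(benzyloxy)-8-{(Z)-3-[2,4-bis(benzyloxy)-6-hydroxyphenyl]-1-(4-hydroxyphenyl)-3-oxoprop-1-en-2-yl}-2-(4-methoxyphenyl)chroman-4-one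
Product: 23 (2R,3S)-5,7-bis(benzyloxy)-3-[(2S)-5,7-bis(benzyloxy)-2-(4-methoxyphenyl)-4-oxochroman-8-yl]-2-(4-hydroxyphenyl)chroman-4-one, via para-quinone methide 22 (not isolated)
Conditions: (R)-TRIP (10 mol%), toluene, 4 Å MS, 0 °C
Reagents that add atoms: none
Why: Proposed new method: the phosphoric acid, bound to the ring B hydroxyl and the enone carbonyl, shuttles the phenolic proton to C3 and so converts the 4-hydroxystyryl ketone into its para-quinone methide tautomer 22, whose exocyclic carbon (the future C2) is attacked by the free ring A hydroxyl (2'-OH in chalcone numbering) with rearomatisation of ring B, forming O1–C2. The closest known reaction types are chiral phosphoric acid-catalysed 1,6-additions to para-quinone methides generated in situ from 4-hydroxybenzyl or 4-hydroxystyryl precursors and the organocatalytic oxa-Michael cyclisation of activated 2'-hydroxychalcones to flavanones. Ring C closes in a 6-exo-trig mode with respect to the quinone methide C=C bond. C2 is set by the catalyst, whose phosphate should hold the quinone carbonyl and the attacking phenol in its chiral pocket and so select one face of the methide carbon, while C3, enolisable alpha to the ketone in 22 and in the product, should settle trans to ring B under thermodynamic control. The step needs site selectivity between the two chromanone halves and catalyst control over the remote C2'' centre: only ring B carries a free para-hydroxyl, so ring F with its 4-methoxyphenyl group cannot form a quinone methide and should stay closed, the bulky 3,3'-aryl groups of the acid are relied on to override the substrate bias, and the reaction is stopped cold at full conversion because the closure is reversible through the same quinone methide.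

Step 16
Reactants: 23 (2R,3S)-5,7-bis(benzyloxy)-3-[(2S)-5,7-bis(benzyloxy)-2-(4-methoxyphenyl)-4-oxochroman-8-yl]-2-(4-hydroxyphenyl)chroman-4-one
Product: 24 (2R,3S)-5,7-dihydroxy-3-[(2S)-5,7-dihydroxy-2-(4-methoxyphenyl)-4-oxochroman-8-yl]-2-(4-hydroxyphenyl)chroman-4-one (CNP0140544.1)
Conditions: H2 (1 atm), 10% Pd/C, EtOAc/THF, rt
Reagents that add atoms: none
Why: Hydrogenolysis of four aryl benzyl ethers over Pd/C under neutral conditions, which should leave the aryl ketones, the methyl ether and the three stereocentres untouched.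

**Compound list**
1 | 2',4',6'-trihydroxyacetophenone | CC(=O)c1c(O)cc(O)cc1O | starting material
2 | 1-[2,4-bis(benzyloxy)-6-hydroxyphenyl]ethan-1-one | CC(=O)c1c(O)cc(OCc2ccccc2)cc1OCc1ccccc1 | intermediate
3 | (E)-1-[2,4-bis(benzyloxy)-6-hydroxyphenyl]-3-(dimethylamino)prop-2-en-1-one | CN(C)/C=C/C(=O)c1c(O)cc(OCc2ccccc2)cc1OCc1ccccc1 | intermediate
4 | 5,7-bis(benzyloxy)-4H-chromen-4-one | O=c1ccoc2cc(OCc3ccccc3)cc(OCc3ccccc3)c12 | intermediate
5 | 4-methoxyphenylboronic acid | COc1ccc(B(O)O)cc1 | starting material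
6 | (2S)-5,7-bis(benzyloxy)-2-(4-methoxyphenyl)chroman-4-one | COc1ccc([C@@H]2CC(=O)c3c(OCc4ccccc4)cc(OCc4ccccc4)cc3O2)cc1 | intermediate
7 | (2S)-5,7-bis(benzyloxy)-8-iodo-2-(4-methoxyphenyl)chroman-4-one | COc1ccc([C@@H]2CC(=O)c3c(OCc4ccccc4)cc(OCc4ccccc4)c(I)c3O2)cc1 | intermediate
8 | (2S)-5,7-bis(benzyloxy)-2-(4-methoxyphenyl)-8-(4,4,5,5-tetramethyl-1,3,2-dioxaborolan-2-yl)chroman-4-one | COc1ccc([C@@H]2CC(=O)c3c(OCc4ccccc4)cc(OCc4ccccc4)c(B4OC(C)(C)C(C)(C)O4)c3O2)cc1 | intermediate
9 | 2,4,6-trihydroxybenzaldehyde | O=Cc1c(O)cc(O)cc1O | starting material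
10 | 2,4-bis(benzyloxy)-6-hydroxybenzaldehyde | O=Cc1c(O)cc(OCc2ccccc2)cc1OCc1ccccc1 | intermediate
11 | 2,4-bis(benzyloxy)-6-[(triisopropylsilyl)oxy]benzaldehyde | O=Cc1c(O[Si](C(C)C)(C(C)C)C(C)C)cc(OCc2ccccc2)cc1OCc1ccccc1 | intermediate
12 | 4-hydroxybenzaldehyde | O=Cc1ccc(O)cc1 | starting material
13 | 4-[(triisopropylsilyl)oxy]benzaldehyde | O=Cc1ccc(O[Si](C(C)C)(C(C)C)C(C)C)cc1 | intermediate
14 | [4-(2,2-dibromovinyl)phenoxy]triisopropylsilane | BrC(Br)=Cc1ccc(O[Si](C(C)C)(C(C)C)C(C)C)cc1 | intermediate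
15 | lithium [4-(triisopropylsilyloxy)phenyl]acetylide | [Li]C#Cc1ccc(O[Si](C(C)C)(C(C)C)C(C)C)cc1 | intermediate
16 | 1-[2,4-bis(benzyloxy)-6-(triisopropylsilyloxy)phenyl]-3-[4-(triisopropylsilyloxy)phenyl]prop-2-yn-1-ol (racemic) | OC(C#Cc1ccc(O[Si](C(C)C)(C(C)C)C(C)C)cc1)c1c(O[Si](C(C)C)(C(C)C)C(C)C)cc(OCc2ccccc2)cc1OCc1ccccc1 | intermediate
17 | 1-[2,4-bis(benzyloxy)-6-(triisopropylsilyloxy)phenyl]-3-[4-(triisopropylsilyloxy)phenyl]prop-2-yn-1-one | O=C(C#Cc1ccc(O[Si](C(C)C)(C(C)C)C(C)C)cc1)c1c(O[Si](C(C)C)(C(C)C)C(C)C)cc(OCc2ccccc2)cc1OCc1ccccc1 | intermediate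
18 | (E)-1-[2,4-bis(benzyloxy)-6-(triisopropylsilyloxy)phenyl]-2-(tributylstannyl)-3-[4-(triisopropylsilyloxy)phenyl]prop-2-en-1-one | CCCC[Sn](CCCC)(CCCC)/C(=C/c1ccc(O[Si](C(C)C)(C(C)C)C(C)C)cc1)C(=O)c1c(O[Si](C(C)C)(C(C)C)C(C)C)cc(OCc2ccccc2)cc1OCc1ccccc1 | intermediate
19 | (E)-1-[2,4-bis(benzyloxy)-6-(triisopropylsilyloxy)phenyl]-2-iodo-3-[4-(triisopropylsilyloxy)phenyl]prop-2-en-1-one | I/C(=C/c1ccc(O[Si](C(C)C)(C(C)C)C(C)C)cc1)C(=O)c1c(O[Si](C(C)C)(C(C)C)C(C)C)cc(OCc2ccccc2)cc1OCc1ccccc1 | intermediate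
20 | (2S)-5,7-bis(benzyloxy)-8-{(Z)-3-[2,4-bis(benzyloxy)-6-(triisopropylsilyloxy)phenyl]-3-oxo-1-[4-(triisopropylsilyloxy)phenyl]prop-1-en-2-yl}-2-(4-methoxyphenyl)chroman-4-one | COc1ccc([C@@H]2CC(=O)c3c(OCc4ccccc4)cc(OCc4ccccc4)c(/C(=C/c4ccc(O[Si](C(C)C)(C(C)C)C(C)C)cc4)C(=O)c4c(O[Si](C(C)C)(C(C)C)C(C)C)cc(OCc5ccccc5)cc4OCc4ccccc4)c3O2)cc1 | intermediate
21 | (2S)-5,7-bis(benzyloxy)-8-{(Z)-3-[2,4-bis(benzyloxy)-6-hydroxyphenyl]-1-(4-hydroxyphenyl)-3-oxoprop-1-en-2-yl}-2-(4-methoxyphenyl)chroman-4-one | COc1ccc([C@@H]2CC(=O)c3c(OCc4ccccc4)cc(OCc4ccccc4)c(/C(=C/c4ccc(O)cc4)C(=O)c4c(O)cc(OCc5ccccc5)cc4OCc4ccccc4)c3O2)cc1 | intermediate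
22 | (2S)-5,7-bis(benzyloxy)-8-{1-[2,4-bis(benzyloxy)-6-hydroxyphenyl]-1-oxo-3-(4-oxocyclohexa-2,5-dien-1-ylidene)propan-2-yl}-2-(4-methoxyphenyl)chroman-4-one (both C3 epimers) | COc1ccc([C@@H]2CC(=O)c3c(OCc4ccccc4)cc(OCc4ccccc4)c(C(C=C4C=CC(=O)C=C4)C(=O)c4c(O)cc(OCc5ccccc5)cc4OCc4ccccc4)c3O2)cc1 | intermediate
23 | (2R,3S)-5,7-bis(benzyloxy)-3-[(2S)-5,7-bis(benzyloxy)-2-(4-methoxyphenyl)-4-oxochroman-8-yl]-2-(4-hydroxyphenyl)chroman-4-one | COc1ccc([C@@H]2CC(=O)c3c(OCc4ccccc4)cc(OCc4ccccc4)c([C@@H]4C(=O)c5c(OCc6ccccc6)cc(OCc6ccccc6)cc5O[C@H]4c4ccc(O)cc4)c3O2)cc1 | intermediate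
24 | (2R,3S)-5,7-dihydroxy-3-[(2S)-5,7-dihydroxy-2-(4-methoxyphenyl)-4-oxochroman-8-yl]-2-(4-hydroxyphenyl)chroman-4-one (CNP0140544.1) | COc1ccc([C@@H]2CC(=O)c3c(O)cc(O)c([C@@H]4C(=O)c5c(O)cc(O)cc5O[C@H]4c4ccc(O)cc4)c3O2)cc1 | target

**Step count**
Total: 16 steps. Longest linear sequence: 9 steps (for example steps 6, 7, 10, 11, 12, 13, 14, 15, 16 from 9; the branches from 1 and from 12 are equally long).

**Steps most likely to fail**

Step 15. Facial selectivity at C2 may be poor if the catalyst does not override the bias of the remote C2'' centre and of the hindered C3–C8'' axis. The reversible closure may also erode a kinetic preference. Fallback with known chemistry: setting out from 21, the classical acid-catalysed chalcone–flavanone isomerisation is run with an achiral Brønsted acid (TsOH, cat., toluene, rt). This should give 23 together with (2S,3R)-5,7-bis(benzyloxy)-3-[(2S)-5,7-bis(benzyloxy)-2-(4-methoxyphenyl)-4-oxochroman-8-yl]-2-(4-hydroxyphenyl)chroman-4-one F1. Because C2'' is fixed, the two are diastereomers and are separated by chromatography; F1 can be returned to the same acid for re-equilibration. The route is rejoined at 23.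

Step 13. Protodeboronation of the hindered, electron-rich boronate may outrun transmetalation, and the aqueous base may open ring F and erode the configuration at C2''. Fallback: setting out from 7 and from stannane 18, which is isolated in step 12 instead of being iodinated, a base-free Stille coupling is run (Pd2(dba)3, AsPh3, CuI, N-methylpyrrolidone, 60 °C). It joins the same two carbons and comes back to the route at 20. No compound outside the list is made (F0).

Step 3. Aryl transfer to the electron-rich 5,7-dialkoxychromone may be slow and the enantioselectivity insufficient. Fallback: setting out from 2, Claisen–Schmidt condensation with 4-methoxybenzaldehyde (KOH, EtOH) gives (E)-1-[2,4-bis(benzyloxy)-6-hydroxyphenyl]-3-(4-methoxyphenyl)prop-2-en-1-one F2. Oxa-Michael closure (NaOAc, EtOH, reflux) gives the racemic flavanone, which is resolved by preparative chromatography on a chiral stationary phase. The unwanted (2R)-5,7-bis(benzyloxy)-2-(4-methoxyphenyl)chroman-4-one F3 is set aside, and the route is rejoined at 6.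

**Further compounds**
F1 | step 15 | (2S,3R)-5,7-bis(benzyloxy)-3-[(2S)-5,7-bis(benzyloxy)-2-(4-methoxyphenyl)-4-oxochroman-8-yl]-2-(4-hydroxyphenyl)chroman-4-one | COc1ccc([C@@H]2CC(=O)c3c(OCc4ccccc4)cc(OCc4ccccc4)c([C@H]4C(=O)c5c(OCc6ccccc6)cc(OCc6ccccc6)cc5O[C@@H]4c4ccc(O)cc4)c3O2)cc1
F0 | step 13 | none | none
F2 | step 3 | (E)-1-[2,4-bis(benzyloxy)-6-hydroxyphenyl]-3-(4-methoxyphenyl)prop-2-en-1-one | COc1ccc(/C=C/C(=O)c2c(O)cc(OCc3ccccc3)cc2OCc2ccccc2)cc1
F3 | step 3 | (2R)-5,7-bis(benzyloxy)-2-(4-methoxyphenyl)chroman-4-one | COc1ccc([C@H]2CC(=O)c3c(OCc4ccccc4)cc(OCc4ccccc4)cc3O2)cc1
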